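**Retrosynthetic overview**

1. The target is reached by removing four methoxymethyl (MOM) ethers from the (2S)-flavanone tetra-MOM ether in the last step.
2. Feature used: ring A carries O1 on C8a and the C4 carbonyl on the neighbouring C4a, and C4a is flanked by the C5 oxygen. This contiguous oxygen/acyl/oxygen array is what a 3-alkoxyaryne gives when an O-nucleophile adds and the aryl anion is then acylated. Cutting O1–C8a and C4–C4a opens ring C to 3,5-bis(methoxymethoxy)benzyne (from an ortho-silylaryl triflate) and a chiral β-silyloxy N-methoxy-N-methylamide.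
3. The amide comes from the ring B methyl ketone by Claisen methoxycarbonylation, Noyori transfer hydrogenation (sets C2), amidation and silylation.
4. Ring B comes from 3',5'-dibromo-4'-hydroxyacetophenone by two successive halogen–metal exchanges, the first taking prenyl bromide and the second methyl (R)-glycidate (side-chain carbinol from the chiral pool); the glycidate ester is then turned into the isopropenyl group.
5. The aryne precursor comes from phloroglucinol by carbamate-directed ortho-silylation. Rings A and B are bought as benzene rings; ring C is the only ring of the target that is formed, in step 18.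

Key step: step 18

Remark on the chemistry: the acyl carbon captured in the key step is carried as an N-methoxy-N-methylamide, not an alkyl ester. Its α-protons are less acidic, its aldolate resists retro-aldol cleavage, and the tetrahedral adduct releases no alkoxide base beside the base-labile flavanone.

Assumption: 3',5'-dibromo-4'-hydroxyacetophenone, prenyl bromide, methyl (R)-glycidate and phloroglucinol are bought.

Abbreviations used in names:
- ArK = 2-(methoxymethoxy)-5-(2-methyl-1,3-dioxolan-2-yl)-3-(3-methylbut-2-en-1-yl)phenyl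
- ArB = 4-(methoxymethoxy)-3-[(2R)-2-(methoxymethoxy)-3-methylbut-3-en-1-yl]-5-(3-methylbut-2-en-1-yl)phenyl

**Route**

Step 1
Reactants: 1 3',5'-dibromo-4'-hydroxyacetophenone
Product: 2 1-[3,5-dibromo-4-(methoxymethoxy)phenyl]ethan-1-one
Conditions: MOMCl, iPr2NEt, CH2Cl2, 0 °C to rt
Reagents that add atoms: chloromethyl methyl ether (MOMCl), COCCl
Why: O-alkylation (Williamson type) of the acidic 2,6-dibromophenol with MOMCl under amine base should be clean, the ketone being inert.

Step 2
Reactants: 2 1-[3,5-dibromo-4-(methoxymethoxy)phenyl]ethan-1-one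
Product: 3 2-[3,5-dibromo-4-(methoxymethoxy)phenyl]-2-methyl-1,3-dioxolane
Conditions: (TMSOCH2)2, TMSOTf (5 mol%), CH2Cl2, −78 to 0 °C; pyridine quench
Reagents that add atoms: 1,2-bis(trimethylsilyloxy)ethane, C[Si](C)(C)OCCO[Si](C)(C)C
Why: Noyori ketalisation masks the ketone under aprotic, low-temperature conditions that should spare the aryl MOM ether.

Step 3
Reactants: 3 2-[3,5-dibromo-4-(methoxymethoxy)phenyl]-2-methyl-1,3-dioxolane; 4 prenyl bromide (1-bromo-3-methylbut-2-ene)
Product: 6 2-[3-bromo-4-(methoxymethoxy)-5-(3-methylbut-2-en-1-yl)phenyl]-2-methyl-1,3-dioxolane, via arylmagnesium chloride 5 (not isolated)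
Conditions: iPrMgCl·LiCl, THF, −15 °C; then Li2CuCl4 (5 mol%), 4, −15 to 0 °C
Reagents that add atoms: none
Why: Knochel bromine–magnesium exchange should stop after one bromine because the ring of 5 is deactivated toward a second exchange, and the Li2CuCl4-catalysed allylic substitution (Kochi-type coupling) should occur at the primary carbon of prenyl bromide, since attack at the other terminus would build a quaternary centre.

Step 4
Reactants: 6 2-[3-bromo-4-(methoxymethoxy)-5-(3-methylbut-2-en-1-yl)phenyl]-2-methyl-1,3-dioxolane; 7 methyl (R)-glycidate (methyl (2R)-oxirane-2-carboxylate)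
Product: 10 methyl (2R)-2-hydroxy-3-ArK-propanoate, via aryllithium 8 (not isolated), via arylmagnesium bromide 9 (not isolated)
Conditions: n-BuLi, THF, −78 °C; MgBr2·OEt2, −78 to −40 °C; CuI (10 mol%), 7, −40 to −20 °C; aq NH4Cl
Reagents that add atoms: none
Why: bromine–lithium exchange, transmetalation to magnesium and CuI-catalysed SN2 opening of the epoxide at its CH2 terminus should outrun attack on the ester at low temperature; the C2–O bond of 7 is not touched, so its (R) centre becomes the (R) carbinol.

Step 5
Reactants: 10 methyl (2R)-2-hydroxy-3-ArK-propanoate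
Product: 11 methyl (2R)-2-(methoxymethoxy)-3-ArK-propanoate
Conditions: MOMCl, iPr2NEt, Bu4NI (cat.), CH2Cl2, 0 to 40 °C
Reagents that add atoms: chloromethyl methyl ether (MOMCl), COCCl
Why: O-alkylation of the secondary alcohol under amine base forms the MOM ether without deprotonating the α-stereocenter.

Step 6
Reactants: 11 methyl (2R)-2-(methoxymethoxy)-3-ArK-propanoate
Product: 13 (3R)-3-(methoxymethoxy)-4-ArK-butan-2-one, via Weinreb amide 12 (not isolated)
Conditions: MeNH(OMe)·HCl, iPrMgCl, THF, −20 °C; then MeMgCl, −20 to 0 °C; aq NH4Cl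
Reagents that add atoms: methylmagnesium chloride, C[Mg]Cl
Why: Weinreb ketone synthesis run in one pot: the chloromagnesium amide converts the ester into 12, and MeMgCl then adds once because the chelated tetrahedral adduct survives until the quench, which should leave the α-alkoxy centre unchanged.

Step 7
Reactants: 13 (3R)-3-(methoxymethoxy)-4-ArK-butan-2-one
Product: 14 2-ArB-2-methyl-1,3-dioxolane
Conditions: Ph3PCH3Br, KN(SiMe3)2, THF, 0 °C; then 13, −78 °C to rt
Reagents that add atoms: methyltriphenylphosphonium bromide, C[P+](c1ccccc1)(c1ccccc1)c1ccccc1.[Br-]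
Why: Wittig methylenation turns the methyl ketone into the isopropenyl group; any enolisation by the ylide should go to the methyl side, so the (R) centre is kept and is a non-epimerisable allylic ether afterwards.

Step 8
Reactants: 14 2-ArB-2-methyl-1,3-dioxolane
Product: 15 1-ArB-ethan-1-one
Conditions: PPTS (cat.), acetone/H2O, 45 °C
Reagents that add atoms: water, O
Why: mild acetal hydrolysis; the dioxolane of a para-alkoxyaryl ketone ionises far more easily than the MOM ethers, and the alkenes should not be protonated by PPTS.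

Step 9
Reactants: 15 1-ArB-ethan-1-one
Product: 16 methyl 3-ArB-3-oxopropanoate
Conditions: NaH, (MeO)2CO, THF, reflux; AcOH quench
Reagents that add atoms: dimethyl carbonate, COC(=O)OC
Why: crossed Claisen condensation of the methyl ketone enolate with dimethyl carbonate, driven by deprotonation of the β-keto ester; no other acidic site is present.

Step 10
Reactants: 16 methyl 3-ArB-3-oxopropanoate
Product: 17 methyl (3S)-3-ArB-3-hydroxypropanoate
Conditions: RuCl[(S,S)-TsDPEN](p-cymene) (1 mol%), HCO2H/Et3N (5:2), DMF, 30 °C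
Reagents that add atoms: none
Why: Noyori asymmetric transfer hydrogenation; the (S,S) catalyst should deliver hydride to the aryl ketone in the sense that gives (S)-1-arylalkanols (aryl as the π-group, CH2CO2Me as the small group, so the descriptor is (S) as for acetophenone), under catalyst control and without touching alkenes or MOM ethers, so the diastereomeric purity of 17 equals the enantioselectivity of this reduction.

Step 11
Reactants: 17 methyl (3S)-3-ArB-3-hydroxypropanoate
Product: 18 (3S)-3-ArB-3-hydroxy-N-methoxy-N-methylpropanamide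
Conditions: MeNH(OMe)·HCl, iPrMgCl, THF, −20 to 0 °C
Reagents that add atoms: N,O-dimethylhydroxylamine hydrochloride, CNOC.Cl
Why: Weinreb amide formation by aminolysis with the chloromagnesium amide, which tolerates the free β-hydroxyl as its magnesium alkoxide without retro-aldol cleavage.

Step 12
Reactants: 18 (3S)-3-ArB-3-hydroxy-N-methoxy-N-methylpropanamide
Product: 19 (3S)-3-ArB-N-methoxy-N-methyl-3-[(trimethylsilyl)oxy]propanamide
Conditions: TMSCl, imidazole, CH2Cl2, 0 °C; Et3N-washed silica
Reagents that add atoms: chlorotrimethylsilane, C[Si](C)(C)Cl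
Why: O-silylation gives the trimethylsilyl ether from which fluoride can later release a proton-free alkoxide.

Step 13
Reactants: 20 phloroglucinol
Product: 21 3,5-bis(methoxymethoxy)phenol
Conditions: MOMCl (2 equiv), iPr2NEt, DMF, 0 °C; chromatography
Reagents that add atoms: chloromethyl methyl ether (MOMCl), COCCl
Why: statistical O-alkylation of the symmetrical triphenol with two equivalents of MOMCl, the bis-ether being separated from the mono- and tris-ethers.

Step 14
Reactants: 21 3,5-bis(methoxymethoxy)phenol
Product: 22 3,5-bis(methoxymethoxy)phenyl N,N-diethylcarbamate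
Conditions: NaH, Et2NCOCl, THF, 0 °C to rt
Reagents that add atoms: N,N-diethylcarbamoyl chloride, CCN(CC)C(=O)Cl
Why: O-carbamoylation of the sodium phenoxide installs the strongest ortho-directing group for the next step.

Step 15
Reactants: 22 3,5-bis(methoxymethoxy)phenyl N,N-diethylcarbamate
Product: 24 3,5-bis(methoxymethoxy)-2-(trimethylsilyl)phenyl N,N-diethylcarbamate, via aryllithium 23 (not isolated)
Conditions: s-BuLi, TMEDA, THF, −78 °C; TMSCl, −78 °C to rt
Reagents that add atoms: chlorotrimethylsilane, C[Si](C)(C)Cl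
Why: directed ortho-metalation (Snieckus type) should take place at the position flanked by the carbamate and one OMOM group, the carbamate outranking OMOM as director, and the TMSCl quench at −78 °C precedes any anionic Fries shift.

Step 16
Reactants: 24 3,5-bis(methoxymethoxy)-2-(trimethylsilyl)phenyl N,N-diethylcarbamate
Product: 25 3,5-bis(methoxymethoxy)-2-(trimethylsilyl)phenol
Conditions: LiAlH4, THF, 0 °C to rt; aq potassium sodium tartrate
Reagents that add atoms: none
Why: hydride cleavage of the aryl carbamate (attack at the carbonyl, loss of phenoxide) leaves MOM ethers and the aryl–silicon bond intact, and the neutral work-up avoids protodesilylation of the electron-rich arylsilane.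

Step 17
Reactants: 25 3,5-bis(methoxymethoxy)-2-(trimethylsilyl)phenol
Product: 26 3,5-bis(methoxymethoxy)-2-(trimethylsilyl)phenyl trifluoromethanesulfonate
Conditions: Tf2O, pyridine, CH2Cl2, −20 to 0 °C
Reagents that add atoms: trifluoromethanesulfonic anhydride, O=S(=O)(OS(=O)(=O)C(F)(F)F)C(F)(F)F
Why: O-triflation of the phenol under pyridine buffering gives the Kobayashi-type ortho-silylaryl triflate.

Step 18
Reactants: 19 (3S)-3-ArB-N-methoxy-N-methyl-3-[(trimethylsilyl)oxy]propanamide; 26 3,5-bis(methoxymethoxy)-2-(trimethylsilyl)phenyl trifluoromethanesulfonate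
Product: 31 (2S)-2-ArB-5,7-bis(methoxymethoxy)-2,3-dihydro-4H-chromen-4-one, via cesium alkoxide 27 (not isolated), via 3,5-bis(methoxymethoxy)benzyne 28 (not isolated), via aryl anion 29 (not isolated), via hemiaminal alkoxide 30 (not isolated)
Conditions: CsF (5 equiv), 18-crown-6, 26 (2 equiv), THF, 0 °C to rt; aq NH4Cl, 0 °C
Reagents that add atoms: none
Why: Proposed new method: fluoride should strip both silyl groups, setting free the cesium alkoxide 27 and, by loss of triflate, the aryne 28; 27 adds to the aryne carbon remote from the flanking OMOM group (O1–C8a), and the aryl anion 29, now ortho to that oxygen, attacks the amide carbonyl (C4–C4a) to give the tetrahedral adduct 30, which releases the ketone only on aqueous quench. The closest known reaction type is the fluoride-induced annulation of arynes with ortho-hydroxybenzoate esters to xanthones (O-nucleophile addition, then acyl capture by the aryl anion); what is new is an aliphatic β-alkoxide carrying enolisable C3 protons. Ring C is closed by a 6-exo-trig attack of the aryl anion on the carbonyl. No stereocenter is formed: C2 was set in step 10 and its C–O bond is never broken, so it is carried over with retention and keeps the (S) descriptor. The step needs regioselective addition to the aryne, secured by the alkoxy group next to the triple bond, which directs the nucleophile to the distal carbon so that the charge develops beside oxygen; it also needs acyl capture to outrun proton transfer from C3 and retro-aldol cleavage, for which the weakly acidic amide α-protons, the absence of any proton source and the persistent adduct 30 (no alkoxide base set free beside the flavanone) are the safeguards.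

Step 19
Reactants: 31 (2S)-2-ArB-5,7-bis(methoxymethoxy)-2,3-dihydro-4H-chromen-4-one
Product: 32 (2S)-5,7-dihydroxy-2-{4-hydroxy-3-[(2R)-2-hydroxy-3-methylbut-3-en-1-yl]-5-(3-methylbut-2-en-1-yl)phenyl}-2,3-dihydro-4H-chromen-4-one
Conditions: 3 M aq HCl, MeOH, 40 °C
Reagents that add atoms: none
Why: acid-catalysed acetal exchange transfers all four MOM groups to methanol; no bond at C2 or at the side-chain carbinol carbon is broken, and the moderate temperature should spare the alkenes and the C2 configuration.

**Compound list**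

1 | 3',5'-dibromo-4'-hydroxyacetophenone | CC(=O)c1cc(Br)c(O)c(Br)c1 | starting material
2 | 1-[3,5-dibromo-4-(methoxymethoxy)phenyl]ethan-1-one | CC(=O)c1cc(Br)c(OCOC)c(Br)c1 | intermediate
3 | 2-[3,5-dibromo-4-(methoxymethoxy)phenyl]-2-methyl-1,3-dioxolane | CC1(OCCO1)c2cc(Br)c(OCOC)c(Br)c2 | intermediate
4 | prenyl bromide (1-bromo-3-methylbut-2-ene) | CC(C)=CCBr | starting material
5 | [3-bromo-2-(methoxymethoxy)-5-(2-methyl-1,3-dioxolan-2-yl)phenyl]magnesium chloride (not isolated) | CC1(OCCO1)c2cc(Br)c(OCOC)c([Mg]Cl)c2 | intermediate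
6 | 2-[3-bromo-4-(methoxymethoxy)-5-(3-methylbut-2-en-1-yl)phenyl]-2-methyl-1,3-dioxolane | CC1(OCCO1)c2cc(Br)c(OCOC)c(CC=C(C)C)c2 | intermediate
7 | methyl (R)-glycidate | COC(=O)[C@H]1CO1 | starting material
8 | ArK-lithium (not isolated) | CC1(OCCO1)c2cc([Li])c(OCOC)c(CC=C(C)C)c2 | intermediate
9 | ArK-magnesium bromide (not isolated) | CC1(OCCO1)c2cc([Mg]Br)c(OCOC)c(CC=C(C)C)c2 | intermediate
10 | methyl (2R)-2-hydroxy-3-ArK-propanoate | COC(=O)[C@H](O)Cc1cc(C2(C)OCCO2)cc(CC=C(C)C)c1OCOC | intermediate
11 | methyl (2R)-2-(methoxymethoxy)-3-ArK-propanoate | COC(=O)[C@H](OCOC)Cc1cc(C2(C)OCCO2)cc(CC=C(C)C)c1OCOC | intermediate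
12 | (2R)-N-methoxy-2-(methoxymethoxy)-N-methyl-3-ArK-propanamide (not isolated) | CON(C)C(=O)[C@H](OCOC)Cc1cc(C2(C)OCCO2)cc(CC=C(C)C)c1OCOC | intermediate
13 | (3R)-3-(methoxymethoxy)-4-ArK-butan-2-one | CC(=O)[C@H](OCOC)Cc1cc(C2(C)OCCO2)cc(CC=C(C)C)c1OCOC | intermediate
14 | 2-ArB-2-methyl-1,3-dioxolane | C=C(C)[C@H](OCOC)Cc1cc(C2(C)OCCO2)cc(CC=C(C)C)c1OCOC | intermediate
15 | 1-ArB-ethan-1-one | C=C(C)[C@H](OCOC)Cc1cc(C(C)=O)cc(CC=C(C)C)c1OCOC | intermediate
16 | methyl 3-ArB-3-oxopropanoate | C=C(C)[C@H](OCOC)Cc1cc(C(=O)CC(=O)OC)cc(CC=C(C)C)c1OCOC | intermediate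
17 | methyl (3S)-3-ArB-3-hydroxypropanoate | C=C(C)[C@H](OCOC)Cc1cc([C@@H](O)CC(=O)OC)cc(CC=C(C)C)c1OCOC | intermediate
18 | (3S)-3-ArB-3-hydroxy-N-methoxy-N-methylpropanamide | C=C(C)[C@H](OCOC)Cc1cc([C@@H](O)CC(=O)N(C)OC)cc(CC=C(C)C)c1OCOC | intermediate
19 | (3S)-3-ArB-N-methoxy-N-methyl-3-[(trimethylsilyl)oxy]propanamide (key-step precursor) | C=C(C)[C@H](OCOC)Cc1cc([C@@H](O[Si](C)(C)C)CC(=O)N(C)OC)cc(CC=C(C)C)c1OCOC | intermediate
20 | phloroglucinol | Oc1cc(O)cc(O)c1 | starting material
21 | 3,5-bis(methoxymethoxy)phenol | COCOc1cc(O)cc(OCOC)c1 | intermediate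
22 | 3,5-bis(methoxymethoxy)phenyl N,N-diethylcarbamate | CCN(CC)C(=O)Oc1cc(OCOC)cc(OCOC)c1 | intermediate
23 | [2-(diethylcarbamoyloxy)-4,6-bis(methoxymethoxy)phenyl]lithium (not isolated) | CCN(CC)C(=O)Oc1cc(OCOC)cc(OCOC)c1[Li] | intermediate
24 | 3,5-bis(methoxymethoxy)-2-(trimethylsilyl)phenyl N,N-diethylcarbamate | CCN(CC)C(=O)Oc1cc(OCOC)cc(OCOC)c1[Si](C)(C)C | intermediate
25 | 3,5-bis(methoxymethoxy)-2-(trimethylsilyl)phenol | COCOc1cc(O)c([Si](C)(C)C)c(OCOC)c1 | intermediate
26 | 3,5-bis(methoxymethoxy)-2-(trimethylsilyl)phenyl trifluoromethanesulfonate (aryne precursor) | COCOc1cc(OCOC)c([Si](C)(C)C)c(OS(=O)(=O)C(F)(F)F)c1 | intermediate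
27 | cesium (1S)-1-ArB-3-[methoxy(methyl)amino]-3-oxopropan-1-olate (not isolated) | C=C(C)[C@H](OCOC)Cc1cc([C@@H]([O-])CC(=O)N(C)OC)cc(CC=C(C)C)c1OCOC.[Cs+] | intermediate
28 | 3,5-bis(methoxymethoxy)benzyne (not isolated) | COCOC1=CC(OCOC)=CC#C1 | intermediate
29 | cesium aryl anion: (3S)-3-ArB-3-aryloxy amide whose aryloxy ring carries 3,5-bis(methoxymethoxy) groups and the negative charge on C2, between the ether oxygen and an OMOM group (not isolated) | C=C(C)[C@H](OCOC)Cc1cc([C@@H](Oc2cc(OCOC)cc(OCOC)[c-]2)CC(=O)N(C)OC)cc(CC=C(C)C)c1OCOC.[Cs+] | intermediate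
30 | cesium (2S)-2-ArB-4-[methoxy(methyl)amino]-5,7-bis(methoxymethoxy)-3,4-dihydro-2H-chromen-4-olate, both C4 epimers (not isolated) | C=C(C)[C@H](OCOC)Cc1cc([C@@H]2CC([O-])(N(C)OC)c3c(OCOC)cc(OCOC)cc3O2)cc(CC=C(C)C)c1OCOC.[Cs+] | intermediate
31 | (2S)-2-ArB-5,7-bis(methoxymethoxy)-2,3-dihydro-4H-chromen-4-one (key-step product) | C=C(C)[C@H](OCOC)Cc1cc([C@@H]2CC(=O)c3c(OCOC)cc(OCOC)cc3O2)cc(CC=C(C)C)c1OCOC | intermediate
32 | (2S)-5,7-dihydroxy-2-{4-hydroxy-3-[(2R)-2-hydroxy-3-methylbut-3-en-1-yl]-5-(3-methylbut-2-en-1-yl)phenyl}-2,3-dihydro-4H-chromen-4-one | C=C(C)[C@H](O)Cc1cc([C@@H]2CC(=O)c3c(O)cc(O)cc3O2)cc(CC=C(C)C)c1O | target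

**Step count and risks**

Total step count: 19. Longest linear sequence: 14 steps (steps 1 to 12, then 18 and 19); the aryne precursor branch is steps 13 to 17.

Steps most likely to fail:

1. Step 18 (new method). The aryl anion may take a proton from C3 or from the medium before it is acylated, leaving an open O-aryl ether, or the free aldolate may fragment before it meets the aryne. The fallback uses known chemistry (transfer hydrogenation, Weinreb ketone synthesis, intramolecular Mitsunobu etherification with inversion) and sets out from β-keto ester 16. Reduction with RuCl[(R,R)-TsDPEN](p-cymene) in HCO2H/Et3N should give methyl (3R)-3-ArB-3-hydroxypropanoate F1, and MeNH(OMe)·HCl/iPrMgCl turns it into (3R)-3-ArB-3-hydroxy-N-methoxy-N-methylpropanamide F2. Phloroglucinol 20 with excess MOMCl and NaH gives 1,3,5-tris(methoxymethoxy)benzene F3, which n-BuLi lithiates between two OMOM groups to [2,4,6-tris(methoxymethoxy)phenyl]lithium F4. Addition of F4 (3 equiv) to F2 gives (3R)-3-ArB-3-hydroxy-1-[2,4,6-tris(methoxymethoxy)phenyl]propan-1-one F5. Brief treatment with dilute HCl in MeOH at 0 °C should remove one of the two equivalent carbonyl-flanking MOM groups, the most labile ones, to give (3R)-3-ArB-3-hydroxy-1-[2-hydroxy-4,6-bis(methoxymethoxy)phenyl]propan-1-one F6. PPh3/DIAD then closes ring C by SN2 displacement of the activated benzylic hydroxyl by the phenol with inversion, (3R) to (2S), and the sequence comes back to the route at 31.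

2. Step 4. The aryl nucleophile may attack the ester of 7, or magnesium bromide may open the epoxide to a bromohydrin, in place of the C–C bond formation. The fallback sets out from 6 and builds the carbinol by oxidation of a second prenyl group. Bromine–lithium exchange of 6 (through 8 and 9) and Li2CuCl4-catalysed coupling with prenyl bromide 4 give 2-[4-(methoxymethoxy)-3,5-bis(3-methylbut-2-en-1-yl)phenyl]-2-methyl-1,3-dioxolane F7. Shi epoxidation with the D-fructose-derived ketone and KHSO5 (buffered with K2CO3), stopped at partial conversion, should epoxidise one of the two equivalent prenyl groups to 2-[3-{[(2R)-3,3-dimethyloxiran-2-yl]methyl}-4-(methoxymethoxy)-5-(3-methylbut-2-en-1-yl)phenyl]-2-methyl-1,3-dioxolane F8, with unreacted F7 returned. Diethylaluminium 2,2,6,6-tetramethylpiperidide, Et2Al(TMP), removes a methyl proton and opens the tertiary C–O bond, leaving the secondary C–O bond intact, to give 2-{3-[(2R)-2-hydroxy-3-methylbut-3-en-1-yl]-4-(methoxymethoxy)-5-(3-methylbut-2-en-1-yl)phenyl}-2-methyl-1,3-dioxolane F9. MOMCl/iPr2NEt then gives 14, where the route is rejoined; steps 4 to 7 are bypassed.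

3. Step 19. The isopropenyl or prenyl double bond may be protonated and captured by the freed 4'-hydroxyl (chroman formation) or by methanol before the less labile secondary alkyl MOM ether is cleaved. The fallback replaces protic solvolysis by Lewis-acid-assisted thiolysis: ZnBr2 and n-PrSH in CH2Cl2 at 0 °C transfer the methoxymethyl groups to sulfur within minutes without a free Brønsted acid. It runs from 31 directly to 32 and passes through no new compound (F0).

Further compounds
F1 | step 18 | methyl (3R)-3-ArB-3-hydroxypropanoate | C=C(C)[C@H](OCOC)Cc1cc([C@H](O)CC(=O)OC)cc(CC=C(C)C)c1OCOC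
F2 | step 18 | (3R)-3-ArB-3-hydroxy-N-methoxy-N-methylpropanamide | C=C(C)[C@H](OCOC)Cc1cc([C@H](O)CC(=O)N(C)OC)cc(CC=C(C)C)c1OCOC
F3 | step 18 | 1,3,5-tris(methoxymethoxy)benzene | COCOc1cc(OCOC)cc(OCOC)c1
F4 | step 18 | [2,4,6-tris(methoxymethoxy)phenyl]lithium | COCOc1cc(OCOC)c([Li])c(OCOC)c1
F5 | step 18 | (3R)-3-ArB-3-hydroxy-1-[2,4,6-tris(methoxymethoxy)phenyl]propan-1-one | C=C(C)[C@H](OCOC)Cc1cc([C@H](O)CC(=O)c2c(OCOC)cc(OCOC)cc2OCOC)cc(CC=C(C)C)c1OCOC
F6 | step 18 | (3R)-3-ArB-3-hydroxy-1-[2-hydroxy-4,6-bis(methoxymethoxy)phenyl]propan-1-one | C=C(C)[C@H](OCOC)Cc1cc([C@H](O)CC(=O)c2c(O)cc(OCOC)cc2OCOC)cc(CC=C(C)C)c1OCOC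
F7 | step 4 | 2-[4-(methoxymethoxy)-3,5-bis(3-methylbut-2-en-1-yl)phenyl]-2-methyl-1,3-dioxolane | CC1(OCCO1)c2cc(CC=C(C)C)c(OCOC)c(CC=C(C)C)c2
F8 | step 4 | 2-[3-{[(2R)-3,3-dimethyloxiran-2-yl]methyl}-4-(methoxymethoxy)-5-(3-methylbut-2-en-1-yl)phenyl]-2-methyl-1,3-dioxolane | CC1(C)[C@H](O1)Cc2cc(C3(C)OCCO3)cc(CC=C(C)C)c2OCOC
F9 | step 4 | 2-{3-[(2R)-2-hydroxy-3-methylbut-3-en-1-yl]-4-(methoxymethoxy)-5-(3-methylbut-2-en-1-yl)phenyl}-2-methyl-1,3-dioxolane | C=C(C)[C@H](O)Cc1cc(C2(C)OCCO2)cc(CC=C(C)C)c1OCOC
F0 | step 19 | none | none
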